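**Plan**

- Numbering as in labdanes: ring A = C1–C5/C10, ring B = C5–C10, C18 = the CH2OH carbon on C4, side chain = C11–C16. Retrosynthetic cuts: first C9–C11 (the whole chain, by sp3–sp2 coupling at a C9 enol triflate), then C1–C10 and C4–C5 together in a [4+2] cycloaddition.
- Enabling feature: ring B (O at C6, CH3 on C8 and C10, C7=C8, C9 as a latent C=O) is 2,6-dimethyl-1,4-benzoquinone. Its C5=C10 bond has C10 β and C5–H α to the C6 carbonyl. C1–C4 with CH3 and CH2O on C4 is an (E)-2-methylpenta-2,4-dienyl ether.
- Forward: diene (3 steps) + quinone → ring A built onto ring B by a catalytic enantioselective Diels–Alder reaction → C5 epimerisation → conjugate reduction/C9 triflation → chain coupling → conjugation to the 7-en-6-one → C2=C3 hydrogenation → C6 reduction and inversion → desilylation.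
- Stereochemistry: C4, C5 and C10 from the chiral Lewis acid (endo mode, (E)-diene), C5 then corrected to trans α to C6=O. C9 by protonation anti to C10–CH3. C6 by hydride attack anti to the axial methyl groups followed by SN2 inversion. C13=C14 (E) from a syn-carbocupration.

Key step: step 4

Assumption: the facial sense of the (S)-prolinol-derived oxazaborolidinium catalyst is taken from its accepted pre-transition-state model for enones with an α-C–H; the mirror-image catalyst would be used if the sense proves opposite.

**Step 1**
Reactants: 1 acrolein; 2 ethyl 2-(triphenylphosphoranylidene)propanoate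
Product: 3 ethyl (2E)-2-methylpenta-2,4-dienoate
Conditions: CH2Cl2, 0 °C → rt
Reagents that add atoms: none
Why: Wittig olefination with a stabilised ylide, which should react only at the aldehyde and give the (E)-trisubstituted alkene with the ester trans to the vinyl group.

**Step 2**
Reactants: 3 ethyl (2E)-2-methylpenta-2,4-dienoate
Product: 4 (2E)-2-methylpenta-2,4-dien-1-ol
Conditions: i-Bu2AlH (2.2 equiv), Et2O, −78 → 0 °C; aq. potassium sodium tartrate
Reagents that add atoms: none
Why: 1,2-Reduction of a conjugated ester by an aluminium hydride, which should leave the diene and its (E) geometry untouched.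

**Step 3**
Reactants: 4 (2E)-2-methylpenta-2,4-dien-1-ol
Product: 5 tert-butyl{[(2E)-2-methylpenta-2,4-dien-1-yl]oxy}diphenylsilane
Conditions: TBDPSCl, imidazole, CH2Cl2, 0 °C → rt
Reagents that add atoms: tert-butyl(chloro)diphenylsilane, CC(C)(C)[Si](Cl)(c1ccccc1)c1ccccc1
Why: Imidazole-promoted silylation of a primary alcohol; the bulky silyl ether is a poor Lewis base and should survive the Lewis acid, hydride and base steps that follow.

**Step 4**
Reactants: 5 tert-butyl{[(2E)-2-methylpenta-2,4-dien-1-yl]oxy}diphenylsilane; 6 2,6-dimethyl-1,4-benzoquinone
Product: 7 cis-fused ene-dione, 5-[(tert-butyldiphenylsilyloxy)methyl]-2,5,8a-trimethyl-4a,5,8,8a-tetrahydronaphthalene-1,4-dione (labdane numbering: C6 and C9 ketones, C7=C8, C2=C3; C5–H, C4–CH3 and C10–CH3 on one face, CH2OTBDPS on the other)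
Conditions: 5 (1.5 equiv), (S)-3,3-diphenyl-1-(2-methylphenyl)tetrahydro-1H,3H-pyrrolo[1,2-c][1,3,2]oxazaborole (20 mol %) activated with HN(SO2CF3)2 (18 mol %), CH2Cl2, −78 → −40 °C
Reagents that add atoms: none
Why: Concerted but asynchronous [4+2] cycloaddition (Diels–Alder) in which the cationic boron Lewis acid binds the more basic, unhindered C6 carbonyl of the quinone, so that C10 becomes the electrophilic β-carbon and bonds in advance to the unsubstituted diene terminus C1 while the disubstituted terminus C4, which best carries the developing positive charge, closes onto C5; the closest known reaction types are the oxazaborolidinium-catalysed enantioselective Diels–Alder reaction of alkyl-1,4-benzoquinones and, for the regiochemistry, the BF3-promoted addition of 1-substituted dienes to this same quinone. Ring A (C1–C5, C10) is closed by intermolecular suprafacial–suprafacial cycloaddition onto the preformed ring B, both bonds forming in one transition state. C5 and C10 should come out cis because addition to the quinone C=C is suprafacial, and the quaternary C4 is fixed relative to them by the endo transition state together with the (E) geometry of the diene, which places CH2OTBDPS (outside) syn to C6 and the C4 methyl (inside) syn to C10–CH3. The absolute configuration of all three centres is set by the catalyst, which shields one face of the coordinated enone unit through the α-C–H···O contact and stacking over its aryl group. The step needs regio-, endo- and facial selectivity and must overcome the low s-cis population of a diene with an inside methyl group: the first is secured by the Lewis acid at the C6 carbonyl and by avoidance of a bond between the two fully substituted carbons C4 and C10, the second by secondary overlap with the quinone ring, the third by the catalyst, and the reactivity by cationic activation of a doubly activated dienophile. The two C=C bonds of the quinone are related by its twofold axis, so no site selectivity is required.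

**Step 5**
Reactants: 7 cis-fused ene-dione
Product: 8 trans-fused ene-dione (C5 epimer of 7: C5–H now on the face of CH2OTBDPS, opposite to C4–CH3 and C10–CH3)
Conditions: DBU (0.2 equiv), CH2Cl2, 0 °C → rt
Reagents that add atoms: none
Why: Base-mediated epimerisation through the C5 enolate of the ene-dione (the known cis-to-trans isomerisation of angular-methyl quinone–diene adducts); C5 is the only enolisable ring-fusion centre and reprotonation under equilibrium should give the trans-fused isomer, while C4 and C10 cannot change.

**Step 6**
Reactants: 8 trans-fused ene-dione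
Product: 10 C9 enol triflate (6-oxo, C8=C9–OTf, C7H2, C2=C3; trans ring fusion kept), via lithium C9 enolate 9 (not isolated)
Conditions: LiBH(s-Bu)3 (1.05 equiv), THF, −78 °C; then N-(5-chloropyridin-2-yl)bis(trifluoromethanesulfonyl)imide, −78 → −20 °C
Reagents that add atoms: N-(5-chloropyridin-2-yl)bis(trifluoromethanesulfonyl)imide, FC(F)(F)S(=O)(=O)N(c1ccc(Cl)cn1)S(=O)(=O)C(F)(F)F
Why: Conjugate reduction with enolate trapping: the bulky hydride should add 1,4 to the C9 enone at the unsubstituted β-carbon C7 (C8 is blocked by its methyl group), and the regiodefined C9 enolate is O-triflated at low temperature before it can equilibrate; no stereocentre is formed, and this step tells the C9 carbonyl from the C6 carbonyl.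

**Step 7**
Reactants: 11 methyl but-2-ynoate
Product: 12 methyl (2E)-3-methylpenta-2,4-dienoate
Conditions: CH2=CHMgBr (2.0 equiv), CuI (1.0 equiv), THF, −40 °C; then 11, −78 °C; MeOH then aq. NH4Cl at −78 °C
Reagents that add atoms: vinylmagnesium bromide, C=C[Mg]Br
Why: syn-Carbocupration of an ynoate, in which vinyl and copper add to the same side, so that protonation at low temperature should give the (E)-dienoate with the vinyl group trans to the ester.

**Step 8**
Reactants: 10 C9 enol triflate; 12 methyl (2E)-3-methylpenta-2,4-dienoate
Product: 14 β,γ-unsaturated ketone carrying the full side chain (6-oxo, C8=C9, C2=C3, C13=C14 (E), CH2OTBDPS on C4), via B-alkyl borane 13 (not isolated)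
Conditions: 12 (1.3 equiv), 9-BBN-H (1.1 equiv), THF, 0 °C → rt; then 10, PdCl2(dppf)·CH2Cl2 (10 mol %), AsPh3 (10 mol %), Cs2CO3 (2 equiv), DMF/THF/H2O, rt
Reagents that add atoms: none
Why: Anti-Markovnikov hydroboration of the terminal vinyl group followed by B-alkyl Suzuki–Miyaura coupling with the enol triflate, which should join C11 to C9 with retention at the sp2 carbon and bring in the whole chain with its (E)-enoate; no stereocentre is formed.

**Step 9**
Reactants: 14 β,γ-unsaturated ketone
Product: 15 7-en-6-one (C9–H on the face of C5–H; chain, C4–CH3 and C10–CH3 on the other face; C2=C3 still present)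
Conditions: DBU (1.0 equiv), toluene, rt, stopped at full conversion
Reagents that add atoms: none
Why: Base-catalysed conjugation of a β,γ-unsaturated ketone through the C6 dienolate; γ-protonation at C9 should occur anti to the adjacent axial C10 methyl group, which places the chain cis to C10–CH3, and stopping at full conversion keeps this kinetic C9 configuration while C5 stays in its stable trans arrangement.

**Step 10**
Reactants: 15 7-en-6-one
Product: 16 7-en-6-one with saturated ring A
Conditions: RhCl(PPh3)3 (10 mol %), H2 (1 atm), toluene/EtOH, rt
Reagents that add atoms: none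
Why: Homogeneous hydrogenation, which should reduce the cis-disubstituted C2=C3 bond far faster than the two trisubstituted, conjugated alkenes (C7=C8 and C13=C14).

**Step 11**
Reactants: 16 7-en-6-one with saturated ring A
Product: 17 6-epi allylic alcohol (C6–OH axial, on the face of C4–CH3 and C10–CH3)
Conditions: NaBH4, CeCl3·7H2O, MeOH/THF, −78 → −40 °C
Reagents that add atoms: none
Why: Luche 1,2-reduction of the enone; hydride should attack C6 from the face opposite to the two syn-axial methyl groups on C4 and C10, giving the axial alcohol that is the substrate for inversion, while both esters and the enoate stay intact.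

**Step 12**
Reactants: 17 6-epi allylic alcohol
Product: 18 C6 4-nitrobenzoate with inverted C6 (ester oxygen equatorial, on the face of C5–H)
Conditions: PPh3, DIAD, 4-nitrobenzoic acid, toluene, 0 °C → rt
Reagents that add atoms: 4-nitrobenzoic acid, OC(=O)c1ccc(cc1)[N+](=O)[O-]
Why: Mitsunobu inversion, in which the carboxylate displaces the alkoxyphosphonium group by SN2 from the open face, so the axial C6–O bond should become the equatorial one required by the target.

**Step 13**
Reactants: 18 C6 4-nitrobenzoate
Product: 19 C6 alcohol with the target configuration, C18 still silylated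
Conditions: K2CO3, MeOH, rt
Reagents that add atoms: none
Why: Methanolysis (transesterification) of the activated aryl ester; the methyl enoate only exchanges methoxide with itself and the silyl ether is stable.

**Step 14**
Reactants: 19 C6 alcohol, C18 silyl ether
Product: 20 CNP0149445.1, methyl (13E)-6,18-dihydroxylabda-7,13-dien-15-oate of the ent series (C5–H, C9–H, C6–OH and CH2OH on one face; C10–CH3, C4–CH3 and the C9 chain on the other)
Conditions: Bu4NF, AcOH (buffer), THF, 0 °C → rt
Reagents that add atoms: none
Why: Fluoride-mediated cleavage of the silyl ether, which should not touch the allylic alcohol, the enoate or any stereocentre.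

**Compound list**

1 | acrolein | C=CC=O | starting material
2 | ethyl 2-(triphenylphosphoranylidene)propanoate | CCOC(=O)C(C)=P(c1ccccc1)(c1ccccc1)c1ccccc1 | starting material
3 | ethyl (2E)-2-methylpenta-2,4-dienoate | C=C/C=C(\C)C(=O)OCC | intermediate
4 | (2E)-2-methylpenta-2,4-dien-1-ol | C=C/C=C(\C)CO | intermediate
5 | tert-butyl{[(2E)-2-methylpenta-2,4-dien-1-yl]oxy}diphenylsilane | C=C/C=C(\C)CO[Si](c1ccccc1)(c1ccccc1)C(C)(C)C | intermediate
6 | 2,6-dimethyl-1,4-benzoquinone | CC1=CC(=O)C=C(C)C1=O | starting material
7 | cis-fused ene-dione (Diels–Alder adduct) | O=C1C(C)=CC(=O)[C@H]2[C@@](C)(CO[Si](c3ccccc3)(c3ccccc3)C(C)(C)C)C=CC[C@@]12C | intermediate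
8 | trans-fused ene-dione | O=C1C(C)=CC(=O)[C@@H]2[C@@](C)(CO[Si](c3ccccc3)(c3ccccc3)C(C)(C)C)C=CC[C@@]12C | intermediate
9 | lithium C9 enolate of the 6-ketone | [Li]OC1=C(C)CC(=O)[C@@H]2[C@@](C)(CO[Si](c3ccccc3)(c3ccccc3)C(C)(C)C)C=CC[C@@]12C | intermediate
10 | C9 enol triflate of the 6-ketone | FC(F)(F)S(=O)(=O)OC1=C(C)CC(=O)[C@@H]2[C@@](C)(CO[Si](c3ccccc3)(c3ccccc3)C(C)(C)C)C=CC[C@@]12C | intermediate
11 | methyl but-2-ynoate | CC#CC(=O)OC | starting material
12 | methyl (2E)-3-methylpenta-2,4-dienoate | C=C/C(C)=C/C(=O)OC | intermediate
13 | methyl (2E)-5-(9-borabicyclo[3.3.1]nonan-9-yl)-3-methylpent-2-enoate | COC(=O)/C=C(\C)CCB1C2CCCC1CCC2 | intermediate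
14 | β,γ-unsaturated 6-ketone with side chain (C8=C9, C2=C3) | COC(=O)/C=C(\C)CCC1=C(C)CC(=O)[C@@H]2[C@@](C)(CO[Si](c3ccccc3)(c3ccccc3)C(C)(C)C)C=CC[C@@]12C | intermediate
15 | 7-en-6-one (C2=C3 present) | COC(=O)/C=C(\C)CC[C@@H]1C(C)=CC(=O)[C@@H]2[C@@](C)(CO[Si](c3ccccc3)(c3ccccc3)C(C)(C)C)C=CC[C@@]12C | intermediate
16 | 7-en-6-one, ring A saturated | COC(=O)/C=C(\C)CC[C@@H]1C(C)=CC(=O)[C@@H]2[C@@](C)(CO[Si](c3ccccc3)(c3ccccc3)C(C)(C)C)CCC[C@@]12C | intermediate
17 | 6-epi allylic alcohol | COC(=O)/C=C(\C)CC[C@@H]1C(C)=C[C@H](O)[C@@H]2[C@@](C)(CO[Si](c3ccccc3)(c3ccccc3)C(C)(C)C)CCC[C@@]12C | intermediate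
18 | C6 4-nitrobenzoate (inverted) | COC(=O)/C=C(\C)CC[C@@H]1C(C)=C[C@@H](OC(=O)c3ccc(cc3)[N+](=O)[O-])[C@@H]2[C@@](C)(CO[Si](c4ccccc4)(c4ccccc4)C(C)(C)C)CCC[C@@]12C | intermediate
19 | C6 alcohol, C18 silyl ether | COC(=O)/C=C(\C)CC[C@@H]1C(C)=C[C@@H](O)[C@@H]2[C@@](C)(CO[Si](c3ccccc3)(c3ccccc3)C(C)(C)C)CCC[C@@]12C | intermediate
20 | CNP0149445.1 | COC(=O)/C=C(\C)CC[C@@H]1C(C)=C[C@@H](O)[C@@H]2[C@@](C)(CO)CCC[C@@]12C | target

**Step count and risks**

Total: 14 steps. Longest linear sequence: 13 steps (steps 1–6 and 8–14, from acrolein); step 7 makes the side-chain fragment.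

Steps most likely to fail:

1. Step 4. The inside methyl group of the diene lowers its s-cis population, so the bulky chiral Lewis acid may turn over slowly, and an uncatalysed or acid-promoted background path would erode the enantioselectivity. The fallback replaces catalyst control by resolution. It sets out from 5 and 6: stoichiometric BF3·OEt2 in CH2Cl2 at −78 → −20 °C (a small Lewis acid that binds the same C6 carbonyl and should keep the regiochemistry and endo mode) would give the racemate, that is 7 together with its mirror image ent-7 F1. Preparative chromatography on a chiral stationary phase separates the two, and the route is rejoined at 7.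

2. Step 8. Oxidative addition and transmetalation at a tetrasubstituted triflate next to the quaternary C10 may be slow, the base may enolise and degrade the β,γ-keto triflate meanwhile, and 9-BBN-H may partly reduce the dienoate conjugatively instead of hydroborating it. The fallback moves the sp3–sp2 bond formation from the crowded C9–C11 bond to the open C12–C13 bond. It sets out from 10: Stille coupling with tributyl(vinyl)stannane (Pd(PPh3)4, LiCl, THF, 60 °C) should give the C9-vinyl diene F2. Hydroboration of its terminal vinyl group with 9-BBN-H (the hindered C6 ketone should react more slowly) gives the B-alkyl borane F3, which is not isolated. Suzuki–Miyaura coupling of F3 with the known methyl (2E)-3-iodobut-2-enoate, C/C(I)=C\C(=O)OC (PdCl2(dppf)·CH2Cl2, AsPh3, Cs2CO3, DMF/H2O, rt), rejoins the route at 14.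

3. Step 12. The axial C6–O bond is anti-periplanar to C5–H and flanked by two syn-axial methyl groups, so elimination to a ring B diene or ionisation may outrun the SN2 displacement. The fallback replaces inversion by thermodynamic control. It sets out from 17: reversible hydrogen transfer with (η5-C5Ph5)Ru(CO)2Cl (5 mol %) and KOt-Bu (5 mol %) in toluene should equilibrate the C6 epimers. The equatorial alcohol should be favoured, since it has one syn-pentane contact with C18 against two syn-axial methyl contacts for the axial one. The route is rejoined at 19, skipping 18; this fallback makes no new compound (F0).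

**Further compounds**

F1 | step 4 | mirror image of cis-fused ene-dione 7 (second half of the racemate) | O=C1C(C)=CC(=O)[C@@H]2[C@](C)(CO[Si](c3ccccc3)(c3ccccc3)C(C)(C)C)C=CC[C@]12C
F2 | step 8 | C9-vinyl diene (6-oxo, C8=C9–CH=CH2, C2=C3) | C=CC1=C(C)CC(=O)[C@@H]2[C@@](C)(CO[Si](c3ccccc3)(c3ccccc3)C(C)(C)C)C=CC[C@@]12C
F3 | step 8 | B-alkyl borane from F2 (9-BBN on C12) | C(CC1=C(C)CC(=O)[C@@H]2[C@@](C)(CO[Si](c3ccccc3)(c3ccccc3)C(C)(C)C)C=CC[C@@]12C)B1C2CCCC1CCC2
F0 | step 12 | none | none
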